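If you have to say what the ash flask will hold at 6.1 h, work with the fraction of starting material left and not the fraction made, for then each flask folds into one dimensionless number.

| setting | alder | birch | ash |
|---|---|---|---|
| starting material | 0.800 M | 0.800 M | 0.260 M |
| free catalyst | 0.0400 M | 0.0800 M | 0.0130 M |
| time |  |  | 6.1 h |

| alder run: time / h | alder run: [starting material] / M | birch run: time / h | birch run: [starting material] / M |
|---|---|---|---|
| 0.24 | 0.759 | 0.24 | 0.740 |
| 0.46 | 0.724 | 0.46 | 0.682 |
| 0.88 | 0.661 | 0.88 | 0.609 |
| 1.7 | 0.569 | 1.7 | 0.480 |
| 3.2 | 0.475 | 3.2 | 0.336 |
| 6.1 | 0.381 | 6.1 | 0.227 |

(readings scatter by 0.004 M)

1. the power of [free catalyst] that the first rate follows, about the charge of the alder run; measure it at two percent of starting material made into product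
2. starting material in the ash run at 6.1 h, as a share of the starting material charged

- Overall: starting material -> product, with free catalyst as catalyst.
- Constant volume, constant temperature.
- An order is taken over about fifteen percent of the charge, up and down.

Call that number the exposure, minus the natural logarithm of the fraction left: it counts the e-foldings a flask has been through, the time integral of a pseudo-first-order rate constant. While the rate follows the first power of starting material, the starting charge cancels out of it, so of the two charges in which the ash run differs from the alder run, free catalyst is the one to reckon with. The alder run reached an exposure of 0.742 at 6.1 h and the birch run, with twice the catalyst, 1.26, which reads as exposure following a power of 0.764 of the free catalyst charged. With 0.325 of the alder catalyst, I reckon the ash run at 0.314, leaving 73.0 %.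

Was one number enough? At 1.7 h the same two runs read a power of 0.584, lower, so the power drifts with time; that early power leaves 68.1 %. I commit to the middle, 70.5 %.

The forecast, reasoning that “The fall tracks time better than product”, gave 62 % (50 % to 74 %), lower than mine, and for the first rate a power of 0.6 (0.42 to 0.8).

The flask gives 68.4 % and, for the first rate, a power of 0.65.

    2 free catalyst ⇌ catalyst dimer, settled at all times (47.90 M⁻¹)
    free catalyst + starting material → product + free catalyst (12.78 M⁻¹ h⁻¹)
    free catalyst → spent catalyst (0.8640 h⁻¹)
    starting material → decomposed substrate (0.03114 h⁻¹)

The ash run's 68.4 % is an exposure of 0.380, more starting material left than the forecast said and less than I said. The same ash run with the step from free catalyst to spent catalyst taken away leaves 45.9 %, an exposure of 0.778. So that step costs the ash run about half of its exposure, from 0.778 down to 0.380.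

The runs stem from a simulated flask on assumed constants; the scatter is artificial.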